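In a one-step world substrate would turn into product as it disappears, but in Sunday's flask substrate is down to 2.8% at 4.00 min while product stands at 21.4%, so I take a hidden intermediate to hold the rest.

| flask | substrate | reagent | precatalyst | remark | time |
|---|---|---|---|---|---|
| Sunday's | 20 mM | 22 mM | 20 µM | run made earlier |  |
| Monday's | 10 mM | 22 mM | 20 µM | run made earlier |  |
| Friday's | 40 mM | 22 mM | 20 µM | run made earlier |  |
| Wednesday's | 20 mM | 22 mM | 30 µM | run made earlier |  |
| delta | 20 mM | 22.0 mM (fed, over 40.0 min) | 20 µM | a stirred flask in which reagent is dosed at a steady rate over 40.0 min without added volume, worked up at 40 min | 40 min |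
| alpha | 20 mM (fed, over 40.0 min) | 22.0 mM | 20 µM | a stirred flask in which substrate is dosed at a steady rate over 40.0 min without added volume, worked up at 40 min | 40 min |
| beta | 20 mM | 22.0 mM | 20 µM | one stirred flow tank at steady state, fed with the mixture as stated, mean residence time 40 min |  |
| zeta | 20 mM | 22.0 mM | 20 µM | everything together in a closed stirred flask, run for 40 min | 40 min |

| run | time / min | product / % | substrate / % |
|---|---|---|---|
| Sunday's | 4.00 | 21.4 | 2.8 |
| Sunday's | 8.00 | 42.1 | 0.8 |
| Sunday's | 12.0 | 56.3 | 0 |
| Sunday's | 15.0 | 62.2 | 0 |
| Sunday's | 20.0 | 70.5 | 1.6 |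
| Sunday's | 25.0 | 75.2 | 2.1 |
| Monday's | 2.50 | 9.4 | 5.0 |
| Monday's | 8.00 | 46.7 | 1.1 |
| Monday's | 15.0 | 72.3 | 0.1 |
| Monday's | 20.0 | 81.2 | 0 |
| Monday's | 30.0 | 90.3 | 0 |
| Monday's | 40.0 | 95.6 | 0 |
| Friday's | 6.00 | 29.4 | 0.4 |
| Friday's | 12.0 | 42.9 | 0 |
| Friday's | 20.0 | 50.4 | 0.7 |
| Friday's | 25.0 | 54.2 | 0 |
| Friday's | 30.0 | 53.2 | 0 |
| Friday's | 40.0 | 54.2 | 2.3 |
| Wednesday's | 4.00 | 32.3 | 0 |
| Wednesday's | 10.0 | 60.1 | 0.2 |
| Wednesday's | 20.0 | 78.2 | 0 |
| Wednesday's | 30.0 | 86.1 | 0 |
| Wednesday's | 40.0 | 90.9 | 0 |

(standard deviation of a reading: 1 percentage point)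

- the stated concentrations are those of everything mixed, before any reaction; amounts are the same in each set-up
- the feed brings no volume worth counting
- the earlier runs were made in a closed, stirred flask

* the set-up with the highest amount of product at the outlet or at the end, in percent of the substrate put in ("none" if the first two lie within 2 percentage points) (delta / alpha / beta / zeta / none)
* amount of product at the outlet or at the end, in percent of the substrate put in, delta
* amount of product at the outlet or at the end, in percent of the substrate put in, alpha
* amount of product at the outlet or at the end, in percent of the substrate put in, beta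
* amount of product at the outlet or at the end, in percent of the substrate put in, zeta

Friday's flask levels off at 21.7 mM of product, close to the 22 mM of reagent charged, so I count one reagent per product, and reagent is the limiting reagent there.

Now carry one quantity. Treat the loss of intermediate as second order, with intermediate and reagent as partners. With precatalyst at 20 µM and the start-up ignored, Sunday's 70.5% at 20.0 min reads as 9.25 min, the lifetime of the intermediate at the full reagent charge. When a fraction f of the reagent remains, you divide that lifetime by f.

My own count is for beta, the tank. Its mean residence time of 40 min holds 4.33 such lifetimes, so at steady state product stands to intermediate as that number times f. Closing this with the reagent balance gives 64.3% product in beta, a little above the forecast's 63.5%.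

The forecast says “Dosing keeps one partner low, so batch wins”: delta 65%, alpha 63%, beta 63.5%, zeta 84%, best zeta.

The flasks give delta 65.4%, alpha 63.6%, beta 64.1%, zeta 84.4%, best zeta.

    substrate + catalyst → catalyst + intermediate (k = 92000 L mol⁻¹ min⁻¹)
    precatalyst → catalyst (k = 0.990 min⁻¹)
    reagent + catalyst + intermediate → catalyst + product (k = 2.60 × 10⁵ L² mol⁻² min⁻¹)

In beta, product at 64.1% leaves 41.7% of the reagent, so the lifetime is 22.2 min, the count is 1.80, and the tank's product-to-intermediate ratio is 1.86. The neighbouring flask is alpha with 88 mM of reagent, 4.40 equiv, close to pseudo-first-order. Its reagent ends at 79% of that charge, so the lifetime is 2.92 min, far shorter than the 40.0 min of dosing. Lifetime over dosing time then gives 7.30% intermediate at the end. That flask ends with 6.78% intermediate and 91.9% product.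

Readings and results were computed with made-up constants.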